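(The data are calculated for substances that don't exist; noise was put on by code.)

Keep the books on G, and enter each mole of it in an account.

| flask | Z | G | E | remark | time |
|---|---|---|---|---|---|
| grey | 34 mM | 1 equiv | 3.4 mM | run made earlier |  |
| green | 34 mM | 1 equiv | 2.3 mM | run made earlier |  |
| red | 34 mM | 1 equiv | 5.1 mM | run made earlier |  |
| blue | 34 mM | 0.50 equiv | 3.4 mM | run made earlier |  |
| midnight | 34 mM (fed, over 3.0 min) | 1.00 equiv | 3.40 mM | all else is in the flask from the start; the feed brings no volume worth counting | 15 min |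
| dawn | 34 mM | 1.00 equiv (fed, over 3.0 min) | 3.40 mM | all else is in the flask from the start; the feed brings no volume worth counting | 15 min |
| winter | 34 mM | 1.00 equiv | 3.40 mM | everything together at the start | 15 min |

- the flask with the highest amount of L, in percent of the Z charged ("all alike" if they lie within 1.5 percentage points) (midnight / dawn / winter / all alike)
- final L, as a percentage of the Z charged, in midnight
- final L, as a percentage of the Z charged, in dawn
- final L, as a percentage of the Z charged, in winter

| run | time / min | L / % | Q / % |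
|---|---|---|---|
| grey | 2.00 | 100.8 | 0 |
| grey | 4.00 | 100.0 | 1.0 |
| grey | 6.00 | 101.3 | 0 |
| grey | 8.00 | 97.6 | 0.2 |
| grey | 10.0 | 99.6 | 0 |
| grey | 12.0 | 100.9 | 1.0 |
| grey | 15.0 | 101.7 | 0.1 |
| green | 1.00 | 100.3 | 2.8 |
| green | 1.33 | 99.7 | 0 |
| green | 2.00 | 98.4 | 0.2 |
| green | 3.00 | 100.2 | 0.1 |
| green | 5.00 | 99.3 | 0 |
| green | 8.00 | 98.7 | 0 |
| green | 12.0 | 98.8 | 0.6 |
| red | 1.00 | 101.1 | 0 |
| red | 1.33 | 99.9 | 1.0 |
| red | 2.00 | 99.9 | 0 |
| red | 3.00 | 100.2 | 0 |
| red | 5.00 | 99.4 | 0 |
| red | 8.00 | 99.7 | 1.4 |
| red | 12.0 | 100.4 | 0.3 |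
| blue | 2.50 | 50.8 | 0 |
| blue | 5.00 | 48.8 | 0.8 |
| blue | 8.00 | 48.4 | 0.2 |
| blue | 10.0 | 51.9 | 0.2 |
| blue | 12.0 | 49.1 | 0 |

(readings scatter by 1 percentage point)

Open the L account with the blue run, where G is the limiting reagent. Average its 5 readings of L and divide by 0.50 equiv: this gives 99.6% for the capture, the share of the G charged that ends as L. It is a reading and carries the scatter of 1 percentage point.

In the blue run the Q account stays within that scatter, and its highest reading is 0.8%.

The E account stays open. In the green run, L already reads 100.3% at 1.00 min, so that reading shows no loss to E beyond the scatter. In midnight, however, G waits beside E while Z arrives over 3.0 min. If E takes G one for one, its charge could claim 10.0% of G.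

So commit to this: winter at 99.6%, midnight between 89.6% and that figure. Give dawn the same range, since no run reads what a waiting Z does. Winter should stand highest.

The forecast differs and gives all alike, with midnight 100% (95% to 102%), dawn 100% (97% to 102%) and winter 100% (98% to 102%); it adds: “Midnight has G in excess during the feed, which was never tested, so it is slightly less certain”.

The flasks give midnight 94.0%, dawn 92.0% and winter 99.9%, so winter ends highest.

    Z + G ⇌ Q (K = 17.6 M⁻¹, k = 643 M⁻¹ min⁻¹)
    Z + G → L, rate k2*[Z] as long as [G] is above zero (k = 66.0 min⁻¹)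
    2 Z → X (k = 1.37 M⁻¹ min⁻¹)
    G + E → D (k = 19.7 M⁻¹ min⁻¹)

Close the midnight books at 15 min: G stands at 0%, and D at 2.06 mM is 6.04% of the G charged. The capture applied to the G not entered as D gives 93.6%, against L at 94.0%. Now take the neighbour of winter with 0.400 equiv of G. The capture gives 39.8%, and that flask gives L at 40.0%, with Z at 32.6% and X at 27.4%.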